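## Structural features

Laxiflorin is a flavanone: a benzopyranone (ring A fused to the oxygen heterocycle, ring C) that carries a 4-hydroxy-3-methoxyphenyl group (ring B) at C2. Ring A is fully substituted (C4a acyl carbon, C5–OH, C6–CH2CH2OH, C7–OH, C8–prenyl, C8a–O1), so three oxygens of a phloroglucinol must be told apart and two different carbon chains placed between them. C2 is the only stereocentre (S; priorities O1 > aryl > C3 > H) and has no stereogenic neighbour, so its configuration must come from a reagent or catalyst. It is also labile, because C2–O1 is a benzylic ether β to the C4 ketone and opens to the 2'-hydroxychalcone by retro-oxa-Michael reaction under base and, more slowly, under acid. The prenyl alkene is the second fragile group: it is lost on hydrogenation, reacts with electrophilic halogen and can cyclise onto the C7 hydroxyl in strong acid; the electron-rich phenols are prone to oxidation. The real difficulty is to combine regiocontrol on a hexasubstituted arene with a late, catalyst-controlled creation of C2. The key step uses the fact that C3 is a bare CH2 between the C4 carbonyl and C2: ring C is the sum of a C4 aldehyde C–H bond and an O1–C2(=C3H2) enol ether, so it can be closed by intramolecular hydroacylation, forming C3–C4 and placing hydrogen on C2.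

## Logic of the disconnections

**21 ⇒ 20.** The three aryl O–CH2OCH3 bonds and the alkyl O–Si bond are cut. All four groups are acid-labile, so one operation releases the target and the phenols and the alcohol stay masked through every organometallic step. The forward step must be acidic enough for four cleavages yet mild enough for the prenyl alkene and C2.

**20 ⇒ 19.** The C3–C4 bond is cut and the C2 hydrogen returned to the aldehyde. This opens ring C and removes the only stereocentre, so 19 is achiral and holds every atom of 20. The forward step must add the aldehyde C–H bond across the enol ether with rhodium at C3, hydride at C2 and control of the enantioface.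

**19 ⇒ 17.** The C4a–CHO bond is cut to a C4a–Br bond. An aldehyde cannot survive the ester methylenation that makes the enol ether, so the formyl group has to come last; a bromine placeholder fixes its position without relying on directed metalation in competition with ring B. The demand is a clean bromine–lithium exchange beside the enol ether and the prenyl group.

**17 ⇒ 14 + 15.** The C8–CH2 bond of the prenyl group is cut. The alkene is incompatible with the bromination and hydrogenolysis used earlier, so it enters after them. The gain is a ring A with a mirror plane in 14, whose two C–Br bonds are equivalent. The forward step needs exchange of only one bromine and coupling at the primary carbon of 15.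

**14 ⇒ 13.** The C2=C3 double bond is cut to a carbonyl, so C3 is supplied as a methylene unit. This turns the sensitive 1-arylvinyl ether into a robust aryl ester and reduces the future O1–C2 bond to an acyl–oxygen bond. The methylenation must work on a hindered ester under non-acidic conditions.

**13 ⇒ 9 + 12.** The acyl C–O bond is cut, which is the convergent union of ring A (9) with ring B (12). The demand is acylation of a hindered, acidic phenol without acid that would attack the acetals.

**12 ⇒ 10.** The aryl O–CH2OCH3 bond is cut; the phenol of ring B must be masked with a group that falls in the last step.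

**9 ⇒ 8.** Both C–Br bonds are cut. The two free ring positions of 8 are equivalent and both ortho to the free hydroxyl, so exhaustive bromination needs no site selection. It must be done before any alkene is present.

**8 ⇒ 7.** The O–benzyl bond is cut. The benzyl group is the temporary marker that sets the future O1 apart from the C5 and C7 oxygens. Hydrogenolysis is safe here because no alkene or halide exists yet.

**7 ⇒ 6 ⇒ 4.** The O–Si bond, then the C–OH and benzylic C–H bonds of the side chain are cut back to a vinyl group. The forward hydroboration must place oxygen on the terminal carbon.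

**4 ⇒ 3.** The C=C bond is cut to the aldehyde. The formyl carbon of 1 thus becomes the benzylic carbon of the C6 hydroxyethyl chain, flanked by the C5 and C7 oxygens exactly as in the target.

**3 ⇒ 2 ⇒ 1.** The two O–CH2OCH3 bonds and then the O–benzyl bond are cut. In 1 the hydroxyl para to the formyl group is the most acidic and is not hydrogen-bonded, which allows it to be marked first; the forward steps depend on that acidity difference.

## Other disconnections considered

**Alternative 1:** The cut takes ring A apart at C8–C8a and C4a–C5. It leaves ring C as the bromo enone A1, (S)-5-bromo-2-[4-(tert-butyldimethylsilyloxy)-3-methoxyphenyl]-2,3-dihydro-4H-pyran-4-one, and C5–C8 as the bis(silyloxy) diene A2, 2-(trimethylsilyloxy)-3-[5-methyl-1-(trimethylsilyloxy)hexa-1,4-dienyl]-4,5-dihydrofuran. In the forward sense A2 would add across C4a=C8a of A1 in a [4+2] reaction. Opening of the C5 ketal would free the hydroxyethyl chain, and loss of HBr and enolisation would aromatise ring A to give A3.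
- In its favour: ring A and all four of its substituents arise in one operation with no ring A protecting group. The polarity of the partners matches the required regiochemistry. C2 would be set beforehand by an asymmetric hetero-Diels–Alder reaction of well-established type.
- Against it here: the dienophile is an electron-rich vinylogous ester and the diene has a fully substituted terminus. The addition would create a quaternary C4a next to a ketal carbon and would probably need Lewis acid or pressure, under which the benzylic C2–O1 bond can ionise. A Michael addition without ring closure is a likely diversion. The C5 ketal could also collapse by loss of silanol and keep the chain oxygen on C5 as a fused dihydrofuran.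
- Comparison: on structure, two bonds and ring A are formed against one bond and ring C in the chosen plan. On mechanism, both key steps are unproven on this substrate; the alternative risks reactivity and cascade fidelity, the chosen plan risks insertion selectivity. On security of the stereo-defining step and on step economy the alternative is the better. The chosen plan makes every ring A bond by dependable aromatic chemistry and confines the speculative event to the penultimate step.

**Alternative 2:** The cut is the single bond C4a–C5. The precursor A4 is (2S)-2-[3-methoxy-4-(methoxymethoxy)phenyl]-6-[5-methyl-1-oxo-1-(2-oxooxolan-3-yl)hex-4-en-2-yl]-2,3-dihydro-4H-pyran-4-one. Under base, C4a (reached through the extended enolate formed by removing the C8 proton) would attack the lactone carbonyl C5. The expelled alkoxide becomes the hydroxyethyl chain and the triketone enolises to ring A, giving A5.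
- In its favour: the fold mirrors a polyketide cyclisation. Ring A, its free hydroxyls and the side chain appear together, and only one acetal remains to be removed, so the end game is shorter than in the chosen plan. Carbonyl condensations of this general kind have closer precedent than the rhodium step, which is a point for the alternative.
- Against it here: the C6 proton between two carbonyls is the most acidic, and its enolate switches off the lactone as an electrophile. C4a is the γ-terminus and must outrun C8 and the oxygen termini. Base also endangers C2: A4 can open at C2–O1 after C3 deprotonation, and A5, a flavanone with a free 5-hydroxyl, equilibrates with its chalcone.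
- Comparison: on structure, the alternative exposes the labile stereocentre to base in the very step that builds ring A, whereas the chosen plan creates C2 after all basic steps. On mechanism it is ionic and conventional against organometallic and new. On step economy it is shorter after the key step, but the assembly of A4 is itself uncertain.

**Alternative 3:** The cut removes both C3–C4 and O1–C2, so ring C is the [4+2] adduct of a ring A ortho-quinone methide and a styrene. The components are the salicylaldehyde A6, 2-hydroxy-4,6-bis(methoxymethoxy)-5-[2-(tert-butyldimethylsilyloxy)ethyl]-3-(3-methylbut-2-enyl)benzaldehyde, and the styrene A7, triisopropyl(2-methoxy-4-vinylphenoxy)silane. With an orthoformate and a chiral Brønsted acid, A6 would form a 4-methoxy quinone methide that takes up A7 to give the 2,4-cis-4-methoxyflavan A8.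
- In its favour: it is the most convergent of the four plans. A6 needs neither bromine placeholders, ester methylenation nor organolithium chemistry, so the precursor is simpler than 19, a point on which the alternative is better. Acid-promoted cycloadditions of such quinone methides with styrenes are a known reaction type, again closer to precedent.
- Against it here: C4 arrives as a methyl ether and must be hydrolysed and oxidised, two more steps on a substrate with acid-sensitive acetals. The cationic intermediate is strongly stabilised by the C5 and C7 oxygens, so it is long-lived, loosely paired with the chiral anion and likely to add stepwise, which makes enantiocontrol uncertain. The acid threatens the acetals, the silyl ether and the prenyl group. C2 of A8 is a benzylic ether activated by a para-silyloxy aryl group and could ionise.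
- Comparison: on structure, two bonds are formed but a redox correction is left, whereas the chosen hydroacylation is a redox-neutral isomerisation that gives the ketone directly. On mechanism it is polar and acid-catalysed against neutral and organometallic; the chosen plan keeps acid away while acid-labile groups are present. On step economy the two are about equal, since the shorter way to A6 and A7 is offset by the steps after A8.

Key step: step 13

Remarks on the chemistry:
- Flavanone numbering (O1, C2, C3, C4, C4a, C5–C8, C8a) is used for the ring A carbons throughout, also in intermediates without ring C.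
- Which antipode of the bisphosphine leads to the 2S product cannot be predicted from first principles. The ligand enantiomer is therefore chosen by trial.
- The structures of 19 and 20 were checked atom by atom against the target (ring A pattern, 3-methoxy-4-oxy pattern of ring B, S descriptor at C2). They agree, so no structural correction was needed.
- The precursor is improved in how it is reached: both ring carbons (C8 and C4a) are addressed through bromine–lithium exchange, not through directed lithiation next to ring B.

## Route

Step 1
Reactants: 1 2,4,6-trihydroxybenzaldehyde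
Product: 2 4-(benzyloxy)-2,6-dihydroxybenzaldehyde
Conditions: BnBr (1.0 equiv), CsHCO3 (1.2 equiv), MeCN, 60 °C
Reagents that add atoms: benzyl bromide, BrCc1ccccc1
Why: Williamson etherification under acidity control; the hydroxyl para to the formyl group is the most acidic and is not hydrogen-bonded, so the weak base should ionise only it and leave the two chelated ortho hydroxyls.

Step 2
Reactants: 2 4-(benzyloxy)-2,6-dihydroxybenzaldehyde
Product: 3 4-(benzyloxy)-2,6-bis(methoxymethoxy)benzaldehyde
Conditions: NaH (2.4 equiv), MOMCl (2.4 equiv), THF/DMF 4:1, 0 °C to rt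
Reagents that add atoms: chloromethyl methyl ether (MOMCl), COCCl
Why: Double deprotonation breaks the hydrogen bonds to the carbonyl, and the hard electrophile O-alkylates both phenoxides (acetal protection).

Step 3
Reactants: 3 4-(benzyloxy)-2,6-bis(methoxymethoxy)benzaldehyde
Product: 4 5-(benzyloxy)-1,3-bis(methoxymethoxy)-2-vinylbenzene
Conditions: Ph3PCH3Br (1.5 equiv), KOtBu (1.4 equiv), THF, 0 °C to rt
Reagents that add atoms: methyltriphenylphosphonium bromide, C[P+](c1ccccc1)(c1ccccc1)c1ccccc1.[Br-]
Why: Wittig methylenation; the small unstabilised ylide should add even to this electron-rich, doubly ortho-substituted aldehyde, and no base-sensitive group is present.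

Step 4
Reactants: 4 5-(benzyloxy)-1,3-bis(methoxymethoxy)-2-vinylbenzene
Product: 6 2-[4-(benzyloxy)-2,6-bis(methoxymethoxy)phenyl]ethan-1-ol, via B-(2-arylethyl)-9-BBN adduct 5 (not isolated)
Conditions: 9-BBN (1.5 equiv), THF, 0 to 40 °C; then 3 M aq. NaOH, 30% H2O2, 0 °C to rt
Reagents that add atoms: hydrogen peroxide, OO
Why: Hydroboration–oxidation; the bulky borane places boron on the terminal carbon of the styrene (anti-Markovnikov), and alkaline peroxide converts the C–B bond into the primary alcohol.

Step 5
Reactants: 6 2-[4-(benzyloxy)-2,6-bis(methoxymethoxy)phenyl]ethan-1-ol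
Product: 7 {2-[4-(benzyloxy)-2,6-bis(methoxymethoxy)phenyl]ethoxy}(tert-butyl)dimethylsilane
Conditions: TBSCl (1.2 equiv), imidazole (2 equiv), CH2Cl2, rt
Reagents that add atoms: tert-butyldimethylsilyl chloride (TBSCl), CC(C)(C)[Si](C)(C)Cl
Why: Standard silylation of a primary alcohol; the silyl ether should survive hydrogenolysis, titanium and lithium reagents and fall in the final acid step.

Step 6
Reactants: 7 {2-[4-(benzyloxy)-2,6-bis(methoxymethoxy)phenyl]ethoxy}(tert-butyl)dimethylsilane
Product: 8 4-[2-(tert-butyldimethylsilyloxy)ethyl]-3,5-bis(methoxymethoxy)phenol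
Conditions: H2 (1 atm), Pd/C (10 wt % palladium on carbon), EtOAc, rt
Reagents that add atoms: none
Why: Hydrogenolysis of the benzyl aryl ether in a non-protic solvent; the acetals and the silyl ether are inert and no alkene or halide is present yet, and the product has a mirror plane so its two free ring positions are equivalent.

Step 7
Reactants: 8 4-[2-(tert-butyldimethylsilyloxy)ethyl]-3,5-bis(methoxymethoxy)phenol
Product: 9 2,6-dibromo-4-[2-(tert-butyldimethylsilyloxy)ethyl]-3,5-bis(methoxymethoxy)phenol
Conditions: NBS (2.05 equiv), CH2Cl2, −78 to 0 °C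
Reagents that add atoms: N-bromosuccinimide, O=C1CCC(=O)N1Br
Why: Electrophilic aromatic bromination; both free positions are ortho to the hydroxyl and ortho or para to the acetal oxygens, so exhaustive bromination needs no site selection, and succinimide takes up the proton so no strong acid is formed.

Step 8
Reactants: 10 vanillic acid (4-hydroxy-3-methoxybenzoic acid)
Product: 12 3-methoxy-4-(methoxymethoxy)benzoic acid, via methoxymethyl ester 11 (not isolated)
Conditions: MOMCl (2.5 equiv), iPr2NEt (3 equiv), CH2Cl2, 0 °C to rt; concentrate; LiOH, THF/MeOH/H2O, rt; cold dilute HCl to pH 4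
Reagents that add atoms: chloromethyl methyl ether (MOMCl), COCCl
Why: Alkylation protects both the phenol and the carboxylate; the acyl acetal (ester) is then saponified selectively, since the aryl acetal is stable to hydroxide and to brief contact with cold dilute acid.

Step 9
Reactants: 9 2,6-dibromo-4-[2-(tert-butyldimethylsilyloxy)ethyl]-3,5-bis(methoxymethoxy)phenol; 12 3-methoxy-4-(methoxymethoxy)benzoic acid
Product: 13 2,6-dibromo-4-[2-(tert-butyldimethylsilyloxy)ethyl]-3,5-bis(methoxymethoxy)phenyl 3-methoxy-4-(methoxymethoxy)benzoate
Conditions: EDC·HCl (1.5 equiv), DMAP (0.5 equiv), CH2Cl2, rt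
Reagents that add atoms: none
Why: Steglich esterification; the acidic dibromophenol is acylated through the N-acylpyridinium ion, and the neutral conditions avoid the HCl that acid chloride formation would bring to the acetals.

Step 10
Reactants: 13 2,6-dibromo-4-[2-(tert-butyldimethylsilyloxy)ethyl]-3,5-bis(methoxymethoxy)phenyl 3-methoxy-4-(methoxymethoxy)benzoate
Product: 14 1,3-dibromo-5-[2-(tert-butyldimethylsilyloxy)ethyl]-4,6-bis(methoxymethoxy)-2-{1-[3-methoxy-4-(methoxymethoxy)phenyl]ethenyloxy}benzene
Conditions: Cp2TiMe2 (3 equiv), toluene/THF, 70 °C, dark; chromatography on Et3N-deactivated silica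
Reagents that add atoms: dimethyltitanocene (Cp2TiMe2), C[Ti](C)(C1C=CC=C1)C1C=CC=C1
Why: Petasis methylenation; thermolysis gives Cp2Ti=CH2, which converts the ester carbonyl into the 1-arylvinyl aryl ether by [2+2] addition and cycloreversion, and the reagent is non-basic and tolerates aryl bromides, acetals and silyl ethers.

Step 11
Reactants: 14 1,3-dibromo-5-[2-(tert-butyldimethylsilyloxy)ethyl]-4,6-bis(methoxymethoxy)-2-{1-[3-methoxy-4-(methoxymethoxy)phenyl]ethenyloxy}benzene; 15 prenyl bromide (1-bromo-3-methylbut-2-ene)
Product: 17 1-bromo-3-[2-(tert-butyldimethylsilyloxy)ethyl]-2,4-bis(methoxymethoxy)-6-{1-[3-methoxy-4-(methoxymethoxy)phenyl]ethenyloxy}-5-(3-methylbut-2-en-1-yl)benzene, via monolithiated arene 16 (not isolated)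
Conditions: n-BuLi (1.05 equiv), THF, −78 °C; CuBr·SMe2 (10 mol %), 15 (1.5 equiv), −78 to 0 °C
Reagents that add atoms: none
Why: Bromine–lithium exchange is faster than any deprotonation at −78 °C, and one equivalent should exchange only one of the two equivalent bromines because the aryllithium resists a second exchange; copper-catalysed allylic substitution at the primary carbon of 15 then places the prenyl group at C8.

Step 12
Reactants: 17 1-bromo-3-[2-(tert-butyldimethylsilyloxy)ethyl]-2,4-bis(methoxymethoxy)-6-{1-[3-methoxy-4-(methoxymethoxy)phenyl]ethenyloxy}-5-(3-methylbut-2-en-1-yl)benzene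
Product: 19 3-[2-(tert-butyldimethylsilyloxy)ethyl]-2,4-bis(methoxymethoxy)-6-{1-[3-methoxy-4-(methoxymethoxy)phenyl]ethenyloxy}-5-(3-methylbut-2-en-1-yl)benzaldehyde, via aryllithium 18 (not isolated)
Conditions: n-BuLi (1.1 equiv), THF, −78 °C; DMF (3 equiv), −78 to 0 °C; pH 7 aq. NH4Cl
Reagents that add atoms: N,N-dimethylformamide, CN(C)C=O
Why: A second bromine–lithium exchange followed by Bouveault formylation; the exchange defines C4a as the only reactive site, so no competition with lithiation of ring B arises, and neutral work-up releases the aldehyde without hydrolysing the enol ether.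

Step 13
Reactants: 19 3-[2-(tert-butyldimethylsilyloxy)ethyl]-2,4-bis(methoxymethoxy)-6-{1-[3-methoxy-4-(methoxymethoxy)phenyl]ethenyloxy}-5-(3-methylbut-2-en-1-yl)benzaldehyde
Product: 20 (2S)-6-[2-(tert-butyldimethylsilyloxy)ethyl]-2-[3-methoxy-4-(methoxymethoxy)phenyl]-5,7-bis(methoxymethoxy)-8-(3-methylbut-2-en-1-yl)chroman-4-one
Conditions: [Rh(cod)2]BF4 (5 mol %), DTBM-SEGPHOS (5.5 mol %, the antipode that furnishes 2S), catalyst solution treated with H2 then purged with argon, dry 1,2-dichloroethane, 60 °C
Reagents that add atoms: none
Why: Proposed new method: oxidative addition of the C4 aldehyde C–H bond of 19 to the cationic bisphosphine complex of monovalent rhodium should give an acyl hydride of trivalent rhodium, held by chelation through the C5 acetal oxygen, which slows loss of CO. Migratory insertion of the tethered 1-arylvinyl ether then places the hydride on the internal carbon C2 and rhodium on the terminal carbon C3, and C–C reductive elimination from the seven-membered acyl alkyl rhodacycle forms C3–C4. The closest known reaction type is the rhodium-catalysed enantioselective intramolecular hydroacylation of 1,1-disubstituted alkenes, for example ortho-(2-substituted allyl)benzaldehydes to 3-substituted tetralones; here the benzylic CH2 of that tether is replaced by the ether oxygen O1. Ring C closes in the 6-endo sense, both alkene carbons ending up in the ring. The C2 stereocentre is controlled by the chiral bisphosphine alone, which selects the enantioface of the enol ether presented to the Rh–H bond (or, if insertion is reversible, the diastereomeric rhodacycle that eliminates faster), since the substrate is achiral. The step needs regioselectivity for the chromanone over the 2-aryl-2-methylbenzofuran-3-one, which should follow from the preference for a primary alkyl–rhodium bond and for hydride delivery to the oxocarbenium-like carbon bearing oxygen and aryl. It also needs chemoselectivity, which the substrate secures because the trisubstituted prenyl alkene could only close a larger ring and the enol ether has no allylic hydrogen and cannot isomerise.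

Step 14
Reactants: 20 (2S)-6-[2-(tert-butyldimethylsilyloxy)ethyl]-2-[3-methoxy-4-(methoxymethoxy)phenyl]-5,7-bis(methoxymethoxy)-8-(3-methylbut-2-en-1-yl)chroman-4-one
Product: 21 laxiflorin, (2S)-5,7-dihydroxy-6-(2-hydroxyethyl)-2-(4-hydroxy-3-methoxyphenyl)-8-(3-methylbut-2-en-1-yl)chroman-4-one
Conditions: 3 M aq. HCl/MeOH (1:4), 40 °C
Reagents that add atoms: none
Why: Acid-catalysed acetal exchange removes the three methoxymethyl ethers and methanolysis cleaves the primary silyl ether; the mild temperature should limit protonation of the prenyl alkene and acid-promoted ring opening at C2, so the S configuration is expected to be kept.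

## Compound list

1 | 2,4,6-trihydroxybenzaldehyde | O=Cc1c(O)cc(O)cc1O | starting material
2 | 4-(benzyloxy)-2,6-dihydroxybenzaldehyde | O=Cc1c(O)cc(OCc2ccccc2)cc1O | intermediate
3 | 4-(benzyloxy)-2,6-bis(methoxymethoxy)benzaldehyde | O=Cc1c(OCOC)cc(OCc2ccccc2)cc1OCOC | intermediate
4 | 5-(benzyloxy)-1,3-bis(methoxymethoxy)-2-vinylbenzene | C=Cc1c(OCOC)cc(OCc2ccccc2)cc1OCOC | intermediate
5 | 9-{2-[4-(benzyloxy)-2,6-bis(methoxymethoxy)phenyl]ethyl}-9-borabicyclo[3.3.1]nonane (not isolated) | COCOc1cc(OCc2ccccc2)cc(OCOC)c1CCB1C2CCCC1CCC2 | intermediate
6 | 2-[4-(benzyloxy)-2,6-bis(methoxymethoxy)phenyl]ethan-1-ol | OCCc1c(OCOC)cc(OCc2ccccc2)cc1OCOC | intermediate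
7 | {2-[4-(benzyloxy)-2,6-bis(methoxymethoxy)phenyl]ethoxy}(tert-butyl)dimethylsilane | CC(C)(C)[Si](C)(C)OCCc1c(OCOC)cc(OCc2ccccc2)cc1OCOC | intermediate
8 | 4-[2-(tert-butyldimethylsilyloxy)ethyl]-3,5-bis(methoxymethoxy)phenol | CC(C)(C)[Si](C)(C)OCCc1c(OCOC)cc(O)cc1OCOC | intermediate
9 | 2,6-dibromo-4-[2-(tert-butyldimethylsilyloxy)ethyl]-3,5-bis(methoxymethoxy)phenol | CC(C)(C)[Si](C)(C)OCCc1c(OCOC)c(Br)c(O)c(Br)c1OCOC | intermediate
10 | vanillic acid (4-hydroxy-3-methoxybenzoic acid) | COc1cc(C(=O)O)ccc1O | starting material
11 | methoxymethyl 3-methoxy-4-(methoxymethoxy)benzoate (not isolated) | COCOC(=O)c1ccc(OCOC)c(OC)c1 | intermediate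
12 | 3-methoxy-4-(methoxymethoxy)benzoic acid | COCOc1ccc(C(=O)O)cc1OC | intermediate
13 | 2,6-dibromo-4-[2-(tert-butyldimethylsilyloxy)ethyl]-3,5-bis(methoxymethoxy)phenyl 3-methoxy-4-(methoxymethoxy)benzoate | COCOc1ccc(C(=O)Oc2c(Br)c(OCOC)c(CCO[Si](C)(C)C(C)(C)C)c(OCOC)c2Br)cc1OC | intermediate
14 | 1,3-dibromo-5-[2-(tert-butyldimethylsilyloxy)ethyl]-4,6-bis(methoxymethoxy)-2-{1-[3-methoxy-4-(methoxymethoxy)phenyl]ethenyloxy}benzene | COCOc1ccc(C(=C)Oc2c(Br)c(OCOC)c(CCO[Si](C)(C)C(C)(C)C)c(OCOC)c2Br)cc1OC | intermediate
15 | prenyl bromide (1-bromo-3-methylbut-2-ene) | CC(C)=CCBr | starting material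
16 | {3-bromo-5-[2-(tert-butyldimethylsilyloxy)ethyl]-4,6-bis(methoxymethoxy)-2-{1-[3-methoxy-4-(methoxymethoxy)phenyl]ethenyloxy}phenyl}lithium (not isolated) | [Li]c1c(OCOC)c(CCO[Si](C)(C)C(C)(C)C)c(OCOC)c(Br)c1OC(=C)c1ccc(OCOC)c(OC)c1 | intermediate
17 | 1-bromo-3-[2-(tert-butyldimethylsilyloxy)ethyl]-2,4-bis(methoxymethoxy)-6-{1-[3-methoxy-4-(methoxymethoxy)phenyl]ethenyloxy}-5-(3-methylbut-2-en-1-yl)benzene | COCOc1ccc(C(=C)Oc2c(Br)c(OCOC)c(CCO[Si](C)(C)C(C)(C)C)c(OCOC)c2CC=C(C)C)cc1OC | intermediate
18 | {3-[2-(tert-butyldimethylsilyloxy)ethyl]-2,4-bis(methoxymethoxy)-6-{1-[3-methoxy-4-(methoxymethoxy)phenyl]ethenyloxy}-5-(3-methylbut-2-en-1-yl)phenyl}lithium (not isolated) | [Li]c1c(OCOC)c(CCO[Si](C)(C)C(C)(C)C)c(OCOC)c(CC=C(C)C)c1OC(=C)c1ccc(OCOC)c(OC)c1 | intermediate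
19 | 3-[2-(tert-butyldimethylsilyloxy)ethyl]-2,4-bis(methoxymethoxy)-6-{1-[3-methoxy-4-(methoxymethoxy)phenyl]ethenyloxy}-5-(3-methylbut-2-en-1-yl)benzaldehyde | O=Cc1c(OCOC)c(CCO[Si](C)(C)C(C)(C)C)c(OCOC)c(CC=C(C)C)c1OC(=C)c1ccc(OCOC)c(OC)c1 | intermediate
20 | (2S)-6-[2-(tert-butyldimethylsilyloxy)ethyl]-2-[3-methoxy-4-(methoxymethoxy)phenyl]-5,7-bis(methoxymethoxy)-8-(3-methylbut-2-en-1-yl)chroman-4-one | COCOc1ccc([C@@H]2CC(=O)c3c(OCOC)c(CCO[Si](C)(C)C(C)(C)C)c(OCOC)c(CC=C(C)C)c3O2)cc1OC | intermediate
21 | laxiflorin, (2S)-5,7-dihydroxy-6-(2-hydroxyethyl)-2-(4-hydroxy-3-methoxyphenyl)-8-(3-methylbut-2-en-1-yl)chroman-4-one | COc1cc([C@@H]2CC(=O)c3c(O)c(CCO)c(O)c(CC=C(C)C)c3O2)ccc1O | target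

## Step count and least certain steps

Total step count: 14. Longest linear sequence: 13 steps (steps 1–7 and 9–14, from 1); step 8 is the one-step side branch from 10.

**Step 13 (key step, new method).**
- What may go wrong: loss of CO from the crowded, doubly ortho-substituted acyl rhodium hydride, which would turn the catalyst into an inert carbonyl complex; insertion with the reverse regiochemistry, leading to five-ring closure; weak enantioface discrimination, because the two substituents on C2 (aryl and aryloxy) differ little in size.
- Fallback (known chemistry only), from 19 back to 20: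
  - Addition of HC≡CMgBr in THF at −78 to 0 °C would give the propargylic alcohol F1. The enol ether serves here as the protecting group of O1.
  - Oxidation with MnO2 in CH2Cl2 would give the ynone F2.
  - PPTS in wet acetone would hydrolyse the enol ether to the ortho-hydroxyaryl ynone F3, which is not isolated. Addition of Et2NH would close it, through the enaminone, to the chromone F4.
  - Asymmetric conjugate addition of the arylboronate F5 would give 20. F5 is made in one step from commercial 4-hydroxy-3-methoxyphenylboronic acid pinacol ester with MOMCl and iPr2NEt. The addition uses [Rh(OH)(cod)]2 and a chiral electron-poor bisphosphine of the MeO-BIPHEP family, the antipode chosen for 2S, in toluene/water at 40–60 °C. Arylboron additions to 5,7-dioxygenated chromones are an established way to flavanones.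

**Step 10.**
- What may go wrong: slow methylenation, because the ester carbonyl is shielded by the two ortho bromines, and hydrolysis of the enol ether during isolation.
- Fallback, from 8 and 12, returning at 18:
  - Esterification of the unhindered phenol 8 with 12 (EDC·HCl, DMAP) would give the ester F6.
  - Methylenation with Cp2TiMe2 would give the symmetric vinyl ether F7.
  - Directed ortho-lithiation between the acetal and vinyloxy oxygens (n-BuLi, TMEDA, THF, −20 °C) would give the aryllithium F8, not isolated, which is prenylated with 15 and CuBr·SMe2 to the monoprenyl vinyl ether F9.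
  - A second lithiation at the remaining ring A position would give 18 directly, which is formylated as in step 12.
  - This path is one step shorter but depends on ring A lithiation outrunning lithiation ortho to the acetal of ring B, which is why it is not the first choice.

**Step 11.**
- What may go wrong: incomplete or double bromine–lithium exchange, and coupling at the tertiary terminus of the allyl system (allylic transposition to the 1,1-dimethylallyl isomer).
- Fallback, from 14 back to 17: the aryllithium 16 is quenched with allyl bromide, which has no regiochemical ambiguity, to give the allyl arene F10. Cross-metathesis with 2-methylbut-2-ene and the second-generation Grubbs catalyst (CH2Cl2, 40 °C) would convert the allyl into the prenyl group. The 1,1-disubstituted enol ether, flanked on both sides, is expected to be too hindered to take part.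

**Step 14.**
- What may go wrong: acid-promoted addition of the C7 hydroxyl to the prenyl alkene (chroman formation), and erosion of the C2 configuration by reversible ring opening.
- Fallback, from 20 back to 21, in two non-protic stages: HF·pyridine buffered with pyridine in THF at 0 °C would remove the silyl group to give the alcohol F11. TMSOTf and 2,2'-bipyridyl in CH2Cl2 at 0 °C, followed by water, would then cleave the three aryl acetals through their silyl ethers.

**Step 1.**
- What may go wrong: over-alkylation at the chelated hydroxyls and C-benzylation of the phloroglucinol ring.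
- Fallback, from 1 back to 2: Mitsunobu etherification with benzyl alcohol, PPh3 and DIAD in THF at 0 °C. It selects the most acidic hydroxyl and cannot C-alkylate. No new compound is made (F0).

## Further compounds

F1 | step 13 | 1-{3-[2-(tert-butyldimethylsilyloxy)ethyl]-2,4-bis(methoxymethoxy)-6-{1-[3-methoxy-4-(methoxymethoxy)phenyl]ethenyloxy}-5-(3-methylbut-2-en-1-yl)phenyl}prop-2-yn-1-ol (racemic) | C#CC(O)c1c(OCOC)c(CCO[Si](C)(C)C(C)(C)C)c(OCOC)c(CC=C(C)C)c1OC(=C)c1ccc(OCOC)c(OC)c1
F2 | step 13 | 1-{3-[2-(tert-butyldimethylsilyloxy)ethyl]-2,4-bis(methoxymethoxy)-6-{1-[3-methoxy-4-(methoxymethoxy)phenyl]ethenyloxy}-5-(3-methylbut-2-en-1-yl)phenyl}prop-2-yn-1-one | C#CC(=O)c1c(OCOC)c(CCO[Si](C)(C)C(C)(C)C)c(OCOC)c(CC=C(C)C)c1OC(=C)c1ccc(OCOC)c(OC)c1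
F3 | step 13 | 1-{3-[2-(tert-butyldimethylsilyloxy)ethyl]-6-hydroxy-2,4-bis(methoxymethoxy)-5-(3-methylbut-2-en-1-yl)phenyl}prop-2-yn-1-one (not isolated) | C#CC(=O)c1c(OCOC)c(CCO[Si](C)(C)C(C)(C)C)c(OCOC)c(CC=C(C)C)c1O
F4 | step 13 | 6-[2-(tert-butyldimethylsilyloxy)ethyl]-5,7-bis(methoxymethoxy)-8-(3-methylbut-2-en-1-yl)-4H-chromen-4-one | O=c1ccoc2c(CC=C(C)C)c(OCOC)c(CCO[Si](C)(C)C(C)(C)C)c(OCOC)c12
F5 | step 13 | 2-[3-methoxy-4-(methoxymethoxy)phenyl]-4,4,5,5-tetramethyl-1,3,2-dioxaborolane | COCOc1ccc(B2OC(C)(C)C(C)(C)O2)cc1OC
F6 | step 10 | 4-[2-(tert-butyldimethylsilyloxy)ethyl]-3,5-bis(methoxymethoxy)phenyl 3-methoxy-4-(methoxymethoxy)benzoate | COCOc1ccc(C(=O)Oc2cc(OCOC)c(CCO[Si](C)(C)C(C)(C)C)c(OCOC)c2)cc1OC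
F7 | step 10 | tert-butyl{2-[2,6-bis(methoxymethoxy)-4-{1-[3-methoxy-4-(methoxymethoxy)phenyl]ethenyloxy}phenyl]ethoxy}dimethylsilane | COCOc1ccc(C(=C)Oc2cc(OCOC)c(CCO[Si](C)(C)C(C)(C)C)c(OCOC)c2)cc1OC
F8 | step 10 | {3-[2-(tert-butyldimethylsilyloxy)ethyl]-2,4-bis(methoxymethoxy)-6-{1-[3-methoxy-4-(methoxymethoxy)phenyl]ethenyloxy}phenyl}lithium (not isolated) | [Li]c1c(OCOC)c(CCO[Si](C)(C)C(C)(C)C)c(OCOC)cc1OC(=C)c1ccc(OCOC)c(OC)c1
F9 | step 10 | tert-butyl{2-[2,6-bis(methoxymethoxy)-4-{1-[3-methoxy-4-(methoxymethoxy)phenyl]ethenyloxy}-3-(3-methylbut-2-en-1-yl)phenyl]ethoxy}dimethylsilane | COCOc1ccc(C(=C)Oc2cc(OCOC)c(CCO[Si](C)(C)C(C)(C)C)c(OCOC)c2CC=C(C)C)cc1OC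
F10 | step 11 | 1-bromo-3-[2-(tert-butyldimethylsilyloxy)ethyl]-2,4-bis(methoxymethoxy)-6-{1-[3-methoxy-4-(methoxymethoxy)phenyl]ethenyloxy}-5-(prop-2-en-1-yl)benzene | C=CCc1c(OCOC)c(CCO[Si](C)(C)C(C)(C)C)c(OCOC)c(Br)c1OC(=C)c1ccc(OCOC)c(OC)c1
F11 | step 14 | (2S)-6-(2-hydroxyethyl)-2-[3-methoxy-4-(methoxymethoxy)phenyl]-5,7-bis(methoxymethoxy)-8-(3-methylbut-2-en-1-yl)chroman-4-one | COCOc1ccc([C@@H]2CC(=O)c3c(OCOC)c(CCO)c(OCOC)c(CC=C(C)C)c3O2)cc1OC
F0 | step 1 | none | none
A1 | alternative 1 | (S)-5-bromo-2-[4-(tert-butyldimethylsilyloxy)-3-methoxyphenyl]-2,3-dihydro-4H-pyran-4-one | COc1cc([C@@H]2CC(=O)C(Br)=CO2)ccc1O[Si](C)(C)C(C)(C)C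
A2 | alternative 1 | 2-(trimethylsilyloxy)-3-[5-methyl-1-(trimethylsilyloxy)hexa-1,4-dienyl]-4,5-dihydrofuran | CC(C)=CCC=C(O[Si](C)(C)C)C1=C(O[Si](C)(C)C)OCC1
A3 | alternative 1 | (2S)-2-[4-(tert-butyldimethylsilyloxy)-3-methoxyphenyl]-5,7-dihydroxy-6-(2-hydroxyethyl)-8-(3-methylbut-2-en-1-yl)chroman-4-one | CC(C)(C)[Si](C)(C)Oc1ccc([C@@H]2CC(=O)c3c(O)c(CCO)c(O)c(CC=C(C)C)c3O2)cc1OC
A4 | alternative 2 | (2S)-2-[3-methoxy-4-(methoxymethoxy)phenyl]-6-[5-methyl-1-oxo-1-(2-oxooxolan-3-yl)hex-4-en-2-yl]-2,3-dihydro-4H-pyran-4-one | COCOc1ccc([C@@H]2CC(=O)C=C(C(CC=C(C)C)C(=O)C3CCOC3=O)O2)cc1OC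
A5 | alternative 2 | (2S)-5,7-dihydroxy-6-(2-hydroxyethyl)-2-[3-methoxy-4-(methoxymethoxy)phenyl]-8-(3-methylbut-2-en-1-yl)chroman-4-one | COCOc1ccc([C@@H]2CC(=O)c3c(O)c(CCO)c(O)c(CC=C(C)C)c3O2)cc1OC
A6 | alternative 3 | 2-hydroxy-4,6-bis(methoxymethoxy)-5-[2-(tert-butyldimethylsilyloxy)ethyl]-3-(3-methylbut-2-enyl)benzaldehyde | O=Cc1c(OCOC)c(CCO[Si](C)(C)C(C)(C)C)c(OCOC)c(CC=C(C)C)c1O
A7 | alternative 3 | triisopropyl(2-methoxy-4-vinylphenoxy)silane | C=Cc1ccc(O[Si](C(C)C)(C(C)C)C(C)C)c(OC)c1
A8 | alternative 3 | (2S,4S)-6-[2-(tert-butyldimethylsilyloxy)ethyl]-4-methoxy-2-[3-methoxy-4-(triisopropylsilyloxy)phenyl]-5,7-bis(methoxymethoxy)-8-(3-methylbut-2-en-1-yl)chromane (2,4-cis) | COc1cc([C@@H]2C[C@H](OC)c3c(OCOC)c(CCO[Si](C)(C)C(C)(C)C)c(OCOC)c(CC=C(C)C)c3O2)ccc1O[Si](C(C)C)(C(C)C)C(C)C
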